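At early times the flask holds no dissolved reagent, so I begin my curves there and then follow one substrate molecule through its forks.

left-handed substrate 0.10 M; gas 17 mM (held); right-handed substrate 0.10 M; time 50 s

    left-handed substrate ⇌ right-handed substrate (k1 = 0.078 s⁻¹)
    2 reagent → homo dimer (k2 = 2.1 M⁻¹ s⁻¹)
    reagent + left-handed substrate → left-handed product (k3 = 3.5 M⁻¹ s⁻¹)
    gas ⇌ reagent, rate k4*(csat - [reagent]) (k4 = 3.6 s⁻¹, csat = 17 mM)
    reagent + right-handed substrate → right-handed product (k5 = 0.050 M⁻¹ s⁻¹)

- reagent is single-handed; left-handed substrate and right-handed substrate are mirror images of each other, charged as a racemate, each of them at the stated concentration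
- a doubled species enters its step squared and goes two at a time
- at the start none of reagent is dissolved
- run time (flask): 50 s
- the handed part of reagent does not stay in what it makes, so the products of the two hands are mirror images too

- red: doubling the transfer coefficient of step 4, all else as stated
- ochre: doubling the saturation concentration of gas, all else as stated

* left-handed product at 50 s, in percent of the left-handed substrate and right-handed substrate together charged
* concentration of reagent in solution at 5.0 s, in percent of saturation
* the change that raises the amount of left-handed product at 50 s, in percent of the left-handed substrate and right-handed substrate together charged most ("none" if none brings more than 2 percentage points) (red / ochre / none)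
* amount of left-handed product at 50 s, in percent of the left-handed substrate and right-handed substrate together charged, after red

[reagent] leaves zero with slope 0.0612 M s⁻¹ and bends at about 0.253 s. Transfer at 3.6 s⁻¹ outruns capture by substrate at 0.355 s⁻¹, and dimer loss at 0.0714 s⁻¹ is smaller still. So I balance transfer against capture and get a plateau of 15.5 mM, which I commit to at 5.0 s as 91.0% of saturation.

Now the molecule. On the left hand it faces a pseudo-first-order capture of 0.0542 s⁻¹ against flipping at 0.078 s⁻¹, so each visit ends in capture with chance 41.0%. On the right hand capture at 7.74 × 10⁻⁴ s⁻¹ is far slower than flipping, so the molecule goes back to the left hand with chance 99.0%; this is a dynamic kinetic resolution with selectivity factor 70.0. It needs 18.5 s on the left hand and spends as long on the right, which gives 36.9 s. Half of the charge starts right-handed and first needs one flip of 12.8 s, counted over the whole charge as 6.41 s. That makes 43.3 s the mean wait, the average time a substrate molecule of either hand spends before capture.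

Left-handed product starts at 0.0271 s⁻¹ as a fraction of the charge and bends at about 4.76 s. Beyond that I take the mean wait as the approximate time constant of the substrate's decay, so by this estimate the substrate crosses the product near 30.0 s, and the product heads for 98.6% of the charge. At 50 s I reckon 67.5%. Red shortens the wait to 41.7 s, giving 68.9%. Ochre doubles my plateau and shortens it to 24.9 s, so I choose ochre.

The forecast says 68.5% (66% to 71%) of left-handed product, above my figure, with 91% of saturation, 69.7% after red, and ochre as the best change, since “doubling the saturation concentration nearly doubles the reagent level”.

The flask gives 68.6%, 91.0%, 69.6% and ochre, which gains 16 percentage points against 1 point for red. At 50.0 s reagent is made 1.00 times as fast as it is used. For the neighbour flask read at 30 s, the mean wait gives 49.3% left-handed product, and that flask holds 50.5%.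

The rate constants were chosen freely.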